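**Plan**
1. Retrosynthesis: the O1–C2 bond of ring C is cut first, as a dehydrogenative benzylic C–H / phenol O–H coupling, which leaves an open-chain (R)-α-methoxydihydrochalcone whose C2 is a plain methylene. The C4–C4a bond is cut next (aryllithium plus Weinreb amide), then C2–C3 (aldehyde plus methoxyacetate).
2. Forward: the C2–C3–C4 chain is grown on the ring B aldehyde, C3 is set by asymmetric hydrogenation, ring A is joined at C4 through an ortho-lithiation whose site is fixed by symmetry, and ring C is closed last.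
3. Enabling feature: C2 is the only benzylic C–H para to a methoxy oxygen (C4'–OMe) and ortho to a ring B oxygen (C2'–O, tied to C3'–O in a temporary diphenyl-dioxole so that its lone pair stays conjugated). This makes C2–H hydridic toward DDQ, and the ring A phenol O1 sits five atoms away, placed for a six-membered closure.
4. Stereochemistry: C3 comes from Ru–BINAP hydrogenation of a (Z)-α-methoxycinnamic acid; C2 is set by C3 during ring closure (2,3-trans).
5. Helpers: the ring B dioxole ketal, the C6 benzyl ether and the C5 methyl ether (the 3,5-dimethoxy pattern is what makes the lithiation site unambiguous) are removed after ring closure by chelation-controlled demethylation at C5 and one hydrogenolysis.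

Key step: step 9

Assumption: by analogy with the hydrogenation of (E)-2-methylbut-2-enoic acid, Ru(OAc)2[(R)-BINAP] is taken to deliver the (R)-acid in step 3; if the sense proves opposite, the (S)-ligand is used and nothing else changes.

**Step 1**
Reactants: 1 2,3-dihydroxy-4-methoxybenzaldehyde; 2 dichlorodiphenylmethane
Product: 3 7-methoxy-2,2-diphenyl-1,3-benzodioxole-4-carbaldehyde
Conditions: Ph2CCl2 (1.2 equiv), K2CO3, MeCN, 60 °C
Reagents that add atoms: dichlorodiphenylmethane (2), ClC(Cl)(c1ccccc1)c1ccccc1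
Why: Double O-alkylation of the catechol by the gem-dichloride (Williamson-type ketalisation) should give the diphenylmethylene ketal, the second C–O bond forming intramolecularly, while the aldehyde is inert to K2CO3.

**Step 2**
Reactants: 3 7-methoxy-2,2-diphenyl-1,3-benzodioxole-4-carbaldehyde; 4 methyl methoxyacetate; 5 sodium hydroxide
Product: 7 (Z)-2-methoxy-3-(7-methoxy-2,2-diphenyl-1,3-benzodioxol-4-yl)prop-2-enoic acid, via methyl ester 6 (not isolated)
Conditions: MeOCH2CO2Me (3 equiv), NaOMe, MeOH–THF, 65 °C; then 2 M aq NaOH, 50 °C; then 1 M HCl to pH 3, 0 °C; crystallisation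
Reagents that add atoms: methyl methoxyacetate (4), COCC(=O)OC; sodium hydroxide (5), [Na+].[OH-]
Why: A Claisen-type aldol condensation of the non-enolisable aldehyde with the ester enolate and E1cB dehydration should give the thermodynamically preferred (Z)-enol-ether ester (aryl trans to carboxyl), which is saponified in the same pot; the ketal tolerates base and brief cold dilute acid.

**Step 3**
Reactants: 7 (Z)-2-methoxy-3-(7-methoxy-2,2-diphenyl-1,3-benzodioxol-4-yl)prop-2-enoic acid
Product: 8 (R)-2-methoxy-3-(7-methoxy-2,2-diphenyl-1,3-benzodioxol-4-yl)propanoic acid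
Conditions: H2 (50 bar), Ru(OAc)2[(R)-BINAP] (1 mol %), MeOH, 40 °C
Reagents that add atoms: none
Why: Carboxylate-directed asymmetric hydrogenation of (Z)-α-alkoxycinnamic acids with Ru–diphosphine dicarboxylates is a well-precedented route to 2-alkoxy-3-arylpropanoic acids; the ligand selects the alkene face and so sets C3 as (R), and a homogeneous catalyst should not hydrogenolyse the ketal.

**Step 4**
Reactants: 8 (R)-2-methoxy-3-(7-methoxy-2,2-diphenyl-1,3-benzodioxol-4-yl)propanoic acid; 9 N,O-dimethylhydroxylamine hydrochloride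
Product: 10 (R)-N,2-dimethoxy-3-(7-methoxy-2,2-diphenyl-1,3-benzodioxol-4-yl)-N-methylpropanamide
Conditions: MeNHOMe·HCl, N,N'-diisopropylcarbodiimide, HOBt (cat.), N-methylmorpholine, CH2Cl2, 0 °C to rt
Reagents that add atoms: N,O-dimethylhydroxylamine hydrochloride (9), CNOC.Cl
Why: Carbodiimide coupling to the Weinreb amide should preserve the stereocentre, since an α-alkoxy acid cannot racemise through an oxazolone.

**Step 5**
Reactants: 11 4-hydroxy-3,5-dimethoxybenzaldehyde (syringaldehyde); 12 benzyl bromide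
Product: 13 4-(benzyloxy)-3,5-dimethoxybenzaldehyde
Conditions: BnBr, K2CO3, DMF, 60 °C
Reagents that add atoms: benzyl bromide (12), BrCc1ccccc1
Why: Williamson ether synthesis on the acidic, doubly flanked phenol.

**Step 6**
Reactants: 13 4-(benzyloxy)-3,5-dimethoxybenzaldehyde; 14 3-chloroperoxybenzoic acid
Product: 16 4-(benzyloxy)-3,5-dimethoxyphenol, via aryl formate 15 (not isolated)
Conditions: mCPBA, CH2Cl2, 0 °C to rt; then K2CO3 (cat.), MeOH, rt
Reagents that add atoms: 3-chloroperoxybenzoic acid (14), OOC(=O)c1cccc(Cl)c1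
Why: Dakin-type Baeyer–Villiger oxidation, in which the electron-rich aryl group migrates to oxygen to give the formate, which is then methanolysed to the phenol.

**Step 7**
Reactants: 16 4-(benzyloxy)-3,5-dimethoxyphenol; 17 chloromethyl methyl ether
Product: 18 2-(benzyloxy)-1,3-dimethoxy-5-(methoxymethoxy)benzene
Conditions: MOMCl, K2CO3, acetone, 50 °C
Reagents that add atoms: chloromethyl methyl ether (17), COCCl
Why: O-alkylation of the phenoxide installs the methoxymethyl ether, which is the ortho-directing group for the next step.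

**Step 8**
Reactants: 18 2-(benzyloxy)-1,3-dimethoxy-5-(methoxymethoxy)benzene; 10 (R)-N,2-dimethoxy-3-(7-methoxy-2,2-diphenyl-1,3-benzodioxol-4-yl)-N-methylpropanamide
Product: 21 (R)-1-[3-(benzyloxy)-6-hydroxy-2,4-dimethoxyphenyl]-2-methoxy-3-(7-methoxy-2,2-diphenyl-1,3-benzodioxol-4-yl)propan-1-one, via aryllithium 19 (not isolated), via methoxymethyl ether ketone 20 (not isolated)
Conditions: 18 (1.3 equiv), n-BuLi, THF, 0 °C; then 10, −78 to 0 °C; then 2 M HCl in MeOH, rt
Reagents that add atoms: none
Why: Directed ortho-metalation between the methoxymethoxy and methoxy groups (the two such positions of 18 are equivalent by symmetry, so only one aryllithium can form) and acylation by the Weinreb amide, whose chelated tetrahedral adduct prevents over-addition; methanolic HCl then releases the ketone and removes the carbonyl-flanked methoxymethyl ether, while the ketal, the benzyl ether and the stereocentre should survive.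

**Step 9**
Reactants: 21 (R)-1-[3-(benzyloxy)-6-hydroxy-2,4-dimethoxyphenyl]-2-methoxy-3-(7-methoxy-2,2-diphenyl-1,3-benzodioxol-4-yl)propan-1-one
Product: 23 (2R,3R)-6-(benzyloxy)-3,5,7-trimethoxy-2-(7-methoxy-2,2-diphenyl-1,3-benzodioxol-4-yl)-2,3-dihydro-4H-chromen-4-one, via benzylic oxocarbenium ion 22 (not isolated)
Conditions: DDQ (1.1 equiv), 4 Å molecular sieves, ClCH2CH2Cl, rt, dark
Reagents that add atoms: none
Why: DDQ forms a charge-transfer complex with ring B of 21 and abstracts hydride from the C2 methylene, the only C–H benzylic to a ring carrying a para methoxy oxygen and a coplanar ortho dioxole oxygen, to give the p-quinone-methide oxocarbenium ion 22 paired with the DDQ hydroquinone anion; after rotation about the C4–aryl bond the ring A phenol O1 adds to C2 and the anion takes up the proton. The closest known reaction type is the DDQ cyclodehydrogenation (dehydrogenative benzylic C–H / phenol O–H coupling) of 2-hydroxy-1,3-diarylpropanes to flavans and of 2'-hydroxydihydrochalcones to flavanones. Ring C closes in the 6-exo-trig mode, counted on the C2=C1' bond of the quinone-methide form, through a chair-like transition state. The new C2 stereocentre is controlled by C3: in the reacting conformer C3–H lies close to the plane of the cation beside ring B (least A(1,3) strain), the C3 methoxy group is antiperiplanar to the incoming O1 (Felkin–Anh polar arrangement), and both ring B and the methoxy group finish equatorial, which is the 2,3-trans (2R,3R) isomer. Three selectivities are needed: site selectivity, secured because ring A is deactivated by its acyl group, by the O1–H···O=C hydrogen bond and by its twisted C6 benzyloxy group, and because no other C–H is activated by a para oxygen; retention at C3, secured because in the same conformer C3–H is nearly orthogonal to the empty orbital, so proton loss to the achiral α-methoxychalcone should be slower than intramolecular capture; and a stop at the flavanone, secured by only a slight excess of DDQ, since C2–H of 23 is deactivated by the C4 carbonyl and by the vinylogous-ester character of O1.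

**Step 10**
Reactants: 23 (2R,3R)-6-(benzyloxy)-3,5,7-trimethoxy-2-(7-methoxy-2,2-diphenyl-1,3-benzodioxol-4-yl)-2,3-dihydro-4H-chromen-4-one
Product: 24 (2R,3R)-6-(benzyloxy)-5-hydroxy-3,7-dimethoxy-2-(7-methoxy-2,2-diphenyl-1,3-benzodioxol-4-yl)-2,3-dihydro-4H-chromen-4-one
Conditions: MgI2·OEt2 (3 equiv), THF, 50 °C; then cold 0.5 M HCl
Reagents that add atoms: none
Why: Chelation-controlled ether cleavage: magnesium binds the C4 carbonyl and the peri C5 methoxy oxygen in a six-membered chelate and iodide removes that methyl group by SN2, a known selective demethylation ortho to a carbonyl; the C7, C4' and aliphatic C3 methyl ethers lack this activation, and the mild conditions should leave both stereocentres and the ketal alone.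

**Step 11**
Reactants: 24 (2R,3R)-6-(benzyloxy)-5-hydroxy-3,7-dimethoxy-2-(7-methoxy-2,2-diphenyl-1,3-benzodioxol-4-yl)-2,3-dihydro-4H-chromen-4-one
Product: 25 (2R,3R)-2-(2,3-dihydroxy-4-methoxyphenyl)-5,6-dihydroxy-3,7-dimethoxy-2,3-dihydro-4H-chromen-4-one
Conditions: H2 (1 atm), Pd/C (10 wt %), EtOAc–MeOH, rt
Reagents that add atoms: none
Why: Heterogeneous catalytic hydrogenolysis cleaves the benzyl ether and the diphenylmethylene ketal (both benzylic C–O bonds) to free the two catechols, under conditions in which the aryl ketone and the dihydroflavonol stereocentres are normally retained.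

**Compound list**
1 | 2,3-dihydroxy-4-methoxybenzaldehyde | COc1ccc(C=O)c(O)c1O | starting material
2 | dichlorodiphenylmethane | ClC(Cl)(c1ccccc1)c1ccccc1 | starting material
3 | 7-methoxy-2,2-diphenyl-1,3-benzodioxole-4-carbaldehyde | COc1ccc(C=O)c2OC(c3ccccc3)(c3ccccc3)Oc12 | intermediate
4 | methyl methoxyacetate | COCC(=O)OC | starting material
5 | sodium hydroxide | [Na+].[OH-] | starting material
6 | methyl (Z)-2-methoxy-3-(7-methoxy-2,2-diphenyl-1,3-benzodioxol-4-yl)prop-2-enoate | CO/C(=C\c1ccc(OC)c2OC(c3ccccc3)(c3ccccc3)Oc12)C(=O)OC | intermediate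
7 | (Z)-2-methoxy-3-(7-methoxy-2,2-diphenyl-1,3-benzodioxol-4-yl)prop-2-enoic acid | CO/C(=C\c1ccc(OC)c2OC(c3ccccc3)(c3ccccc3)Oc12)C(=O)O | intermediate
8 | (R)-2-methoxy-3-(7-methoxy-2,2-diphenyl-1,3-benzodioxol-4-yl)propanoic acid | CO[C@H](Cc1ccc(OC)c2OC(c3ccccc3)(c3ccccc3)Oc12)C(=O)O | intermediate
9 | N,O-dimethylhydroxylamine hydrochloride | CNOC.Cl | starting material
10 | (R)-N,2-dimethoxy-3-(7-methoxy-2,2-diphenyl-1,3-benzodioxol-4-yl)-N-methylpropanamide | CO[C@H](Cc1ccc(OC)c2OC(c3ccccc3)(c3ccccc3)Oc12)C(=O)N(C)OC | intermediate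
11 | 4-hydroxy-3,5-dimethoxybenzaldehyde (syringaldehyde) | COc1cc(C=O)cc(OC)c1O | starting material
12 | benzyl bromide | BrCc1ccccc1 | starting material
13 | 4-(benzyloxy)-3,5-dimethoxybenzaldehyde | COc1cc(C=O)cc(OC)c1OCc1ccccc1 | intermediate
14 | 3-chloroperoxybenzoic acid | OOC(=O)c1cccc(Cl)c1 | starting material
15 | 4-(benzyloxy)-3,5-dimethoxyphenyl formate | COc1cc(OC=O)cc(OC)c1OCc1ccccc1 | intermediate
16 | 4-(benzyloxy)-3,5-dimethoxyphenol | COc1cc(O)cc(OC)c1OCc1ccccc1 | intermediate
17 | chloromethyl methyl ether | COCCl | starting material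
18 | 2-(benzyloxy)-1,3-dimethoxy-5-(methoxymethoxy)benzene | COCOc1cc(OC)c(OCc2ccccc2)c(OC)c1 | intermediate
19 | [3-(benzyloxy)-2,4-dimethoxy-6-(methoxymethoxy)phenyl]lithium | [Li]c1c(OC)c(OCc2ccccc2)c(OC)cc1OCOC | intermediate
20 | (R)-1-[3-(benzyloxy)-2,4-dimethoxy-6-(methoxymethoxy)phenyl]-2-methoxy-3-(7-methoxy-2,2-diphenyl-1,3-benzodioxol-4-yl)propan-1-one | CO[C@H](Cc1ccc(OC)c2OC(c3ccccc3)(c3ccccc3)Oc12)C(=O)c1c(OC)c(OCc2ccccc2)c(OC)cc1OCOC | intermediate
21 | (R)-1-[3-(benzyloxy)-6-hydroxy-2,4-dimethoxyphenyl]-2-methoxy-3-(7-methoxy-2,2-diphenyl-1,3-benzodioxol-4-yl)propan-1-one | CO[C@H](Cc1ccc(OC)c2OC(c3ccccc3)(c3ccccc3)Oc12)C(=O)c1c(OC)c(OCc2ccccc2)c(OC)cc1O | intermediate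
22 | benzylic (p-quinone-methide) oxocarbenium ion derived from 21 by loss of hydride from C2 | CO[C@H]([CH+]c1ccc(OC)c2OC(c3ccccc3)(c3ccccc3)Oc12)C(=O)c1c(OC)c(OCc2ccccc2)c(OC)cc1O | intermediate
23 | (2R,3R)-6-(benzyloxy)-3,5,7-trimethoxy-2-(7-methoxy-2,2-diphenyl-1,3-benzodioxol-4-yl)-2,3-dihydro-4H-chromen-4-one | COc1ccc([C@H]2Oc3cc(OC)c(OCc4ccccc4)c(OC)c3C(=O)[C@@H]2OC)c2OC(c3ccccc3)(c3ccccc3)Oc12 | intermediate
24 | (2R,3R)-6-(benzyloxy)-5-hydroxy-3,7-dimethoxy-2-(7-methoxy-2,2-diphenyl-1,3-benzodioxol-4-yl)-2,3-dihydro-4H-chromen-4-one | COc1ccc([C@H]2Oc3cc(OC)c(OCc4ccccc4)c(O)c3C(=O)[C@@H]2OC)c2OC(c3ccccc3)(c3ccccc3)Oc12 | intermediate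
25 | (2R,3R)-2-(2,3-dihydroxy-4-methoxyphenyl)-5,6-dihydroxy-3,7-dimethoxy-2,3-dihydro-4H-chromen-4-one | COc1ccc([C@H]2Oc3cc(OC)c(O)c(O)c3C(=O)[C@@H]2OC)c(O)c1O | target

**Step count and risks**
Total steps: 11. Longest linear sequence: 8 steps (steps 1–4 and 8–11).

Step 9 is the most likely to fail. The cation 22 may lose its C3 proton to give the achiral α-methoxychalcone, which erodes configuration and yield; 23 may be dehydrogenated further; or the ring A phenol may be oxidised. The fallback sets out from 3 and returns at 23. A boron-mediated Evans syn aldol reaction (Bu2BOTf, i-Pr2NEt, CH2Cl2, −78 °C) of 3 with (R)-4-benzyl-3-(methoxyacetyl)oxazolidin-2-one F1, itself made from (R)-4-benzyloxazolidin-2-one and methoxyacetyl chloride, should give (R)-4-benzyl-3-[(2R,3S)-3-hydroxy-2-methoxy-3-(7-methoxy-2,2-diphenyl-1,3-benzodioxol-4-yl)propanoyl]oxazolidin-2-one F2. AlMe3/MeNHOMe·HCl converts it into (2R,3S)-3-hydroxy-N,2-dimethoxy-3-(7-methoxy-2,2-diphenyl-1,3-benzodioxol-4-yl)-N-methylpropanamide F3. Its lithium alkoxide is acylated with aryllithium 19 to (2R,3S)-1-[3-(benzyloxy)-2,4-dimethoxy-6-(methoxymethoxy)phenyl]-3-hydroxy-2-methoxy-3-(7-methoxy-2,2-diphenyl-1,3-benzodioxol-4-yl)propan-1-one F4, which methanolic HCl converts without isolation into (2R,3S)-1-[3-(benzyloxy)-6-hydroxy-2,4-dimethoxyphenyl]-3-hydroxy-2-methoxy-3-(7-methoxy-2,2-diphenyl-1,3-benzodioxol-4-yl)propan-1-one F5. An intramolecular Mitsunobu etherification (PPh3, diisopropyl azodicarboxylate, THF, 0 °C) then closes the O1–C2 bond with inversion at the carbinol carbon and gives 23.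

Step 3 is the second risk. The bulky ortho-fused ketal may cause poor enantioface discrimination or slow turnover in the hydrogenation. The fallback sets out from 3 and returns at 10. NaBH4 in MeOH reduces 3 to (7-methoxy-2,2-diphenyl-1,3-benzodioxol-4-yl)methanol F6, and PBr3 (Et2O, 0 °C) gives 4-(bromomethyl)-7-methoxy-2,2-diphenyl-1,3-benzodioxole F7. The sodium enolate (NaN(SiMe3)2, THF, −78 °C) of (S)-4-benzyl-3-(methoxyacetyl)oxazolidin-2-one F8, made from (S)-4-benzyloxazolidin-2-one and methoxyacetyl chloride, is alkylated by F7 on the face away from the auxiliary's benzyl group to give (S)-4-benzyl-3-[(R)-2-methoxy-3-(7-methoxy-2,2-diphenyl-1,3-benzodioxol-4-yl)propanoyl]oxazolidin-2-one F9. Transamination with AlMe3/MeNHOMe·HCl gives 10.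

Step 10 is the third risk. Cleavage at the hindered C5 methoxy group, which lies between the carbonyl and the benzyloxy group, may be slow, and partial loss of the benzyl ether may leave a mixture of partly deprotected material. The fallback sets out from 23 and returns at 25, replacing steps 10 and 11. Treatment of 23 with excess BCl3 and pentamethylbenzene (CH2Cl2, −78 to 0 °C) should remove the chelated C5 methyl group, the benzyl ether and the diphenylmethylene ketal in one operation, so that incomplete selectivity among them no longer matters.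

**Further compounds**
F1 | step 9 | (R)-4-benzyl-3-(methoxyacetyl)oxazolidin-2-one | COCC(=O)N1[C@H](Cc2ccccc2)COC1=O
F2 | step 9 | (R)-4-benzyl-3-[(2R,3S)-3-hydroxy-2-methoxy-3-(7-methoxy-2,2-diphenyl-1,3-benzodioxol-4-yl)propanoyl]oxazolidin-2-one | CO[C@H]([C@@H](O)c1ccc(OC)c2OC(c3ccccc3)(c3ccccc3)Oc12)C(=O)N1[C@H](Cc2ccccc2)COC1=O
F3 | step 9 | (2R,3S)-3-hydroxy-N,2-dimethoxy-3-(7-methoxy-2,2-diphenyl-1,3-benzodioxol-4-yl)-N-methylpropanamide | CO[C@H]([C@@H](O)c1ccc(OC)c2OC(c3ccccc3)(c3ccccc3)Oc12)C(=O)N(C)OC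
F4 | step 9 | (2R,3S)-1-[3-(benzyloxy)-2,4-dimethoxy-6-(methoxymethoxy)phenyl]-3-hydroxy-2-methoxy-3-(7-methoxy-2,2-diphenyl-1,3-benzodioxol-4-yl)propan-1-one | CO[C@H]([C@@H](O)c1ccc(OC)c2OC(c3ccccc3)(c3ccccc3)Oc12)C(=O)c1c(OC)c(OCc2ccccc2)c(OC)cc1OCOC
F5 | step 9 | (2R,3S)-1-[3-(benzyloxy)-6-hydroxy-2,4-dimethoxyphenyl]-3-hydroxy-2-methoxy-3-(7-methoxy-2,2-diphenyl-1,3-benzodioxol-4-yl)propan-1-one | CO[C@H]([C@@H](O)c1ccc(OC)c2OC(c3ccccc3)(c3ccccc3)Oc12)C(=O)c1c(OC)c(OCc2ccccc2)c(OC)cc1O
F6 | step 3 | (7-methoxy-2,2-diphenyl-1,3-benzodioxol-4-yl)methanol | COc1ccc(CO)c2OC(c3ccccc3)(c3ccccc3)Oc12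
F7 | step 3 | 4-(bromomethyl)-7-methoxy-2,2-diphenyl-1,3-benzodioxole | COc1ccc(CBr)c2OC(c3ccccc3)(c3ccccc3)Oc12
F8 | step 3 | (S)-4-benzyl-3-(methoxyacetyl)oxazolidin-2-one | COCC(=O)N1[C@@H](Cc2ccccc2)COC1=O
F9 | step 3 | (S)-4-benzyl-3-[(R)-2-methoxy-3-(7-methoxy-2,2-diphenyl-1,3-benzodioxol-4-yl)propanoyl]oxazolidin-2-one | CO[C@H](Cc1ccc(OC)c2OC(c3ccccc3)(c3ccccc3)Oc12)C(=O)N1[C@@H](Cc2ccccc2)COC1=O
F0 | step 10 | none | none
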